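## Retrosynthetic overview

1. Ester C–O bond: formed last, without protecting groups, by Mitsunobu coupling of free 2,3-dihydroxybenzoic acid with (S)-16-methyloctadecan-1-ol.
2. Key step: the C16 stereocentre and the C16–C17 bond are created together by Zr-catalysed asymmetric ethylalumination (ZACA) of achiral heptadec-16-en-1-ol. Protonolysis of the C–Al bond turns the former vinyl CH2 into the methyl branch, so no chiral-pool 2-methylbutyl unit is used.
3. Heptadec-16-en-1-ol: C11–C12 bond by Cu-catalysed coupling of a C11 alkenyl Grignard with 6-bromohexan-1-ol.
4. Rings: none are formed; the benzene ring is bought intact in 2,3-dihydroxybenzoic acid.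

Assumption: the target SMILES encodes (S)-16-methyloctadecyl 2,3-dihydroxybenzoate, and the route is planned for that enantiomer. Both antipodes of the Erker–Negishi catalyst (NMI)2ZrCl2, bis(1-neomenthylindenyl)zirconium dichloride, are taken as available.

## Route

**Step 1**
Reactants: 1, 11-bromoundec-1-ene; 2, 6-bromohexan-1-ol
Product: 3, heptadec-16-en-1-ol
Conditions: 1, Mg, THF, 40 °C (gives undec-10-enylMgBr, 1.3 equiv); 2 pre-treated with MeMgCl (1.0 equiv), THF, −20 °C; Li2CuCl4 (3 mol%), THF/NMP, −20 °C → rt; aq. NH4Cl
Reagents that add atoms: none beyond reactants 1 and 2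
Why: Kochi-type Cu-catalysed sp3–sp3 Grignard/primary alkyl bromide cross-coupling, with the bromo-alcohol masked in situ as its magnesium alkoxide and the terminal alkene inert; C11 + C6 gives the C17 alkenol and no stereocentre is involved.

**Step 2**
Reactants: 3, heptadec-16-en-1-ol; 4, triethylaluminium
Product: 5, (S)-16-methyloctadecan-1-ol
Conditions: Et3Al (4 equiv; the first equivalent forms RO–AlEt2), (+)-(NMI)2ZrCl2 (5–8 mol%), CH2Cl2, 0 → 23 °C, 16 h; then 2 M HCl, 0 °C
Reagents that add atoms: triethylaluminium, CC[Al](CC)CC (its ethyl group becomes C17–C18)
Why: Negishi ZACA reaction, in which the chiral zirconocene adds Et to the internal alkene carbon and Al to the terminal CH2 with catalyst-controlled facial selectivity (expected 90–95% ee in chlorinated solvent), and acid protonolysis converts CH2–Al into the methyl branch; the (−)-catalyst is recalled from the literature as giving (R)-2-alkyl-1-alkanols, which maps to (R)-5, so the (+)-antipode is used for (S)-5, and this sense is confirmed on the first run by Mosher analysis of an O2-quenched aliquot.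

**Step 3**
Reactants: 5, (S)-16-methyloctadecan-1-ol; 6, 2,3-dihydroxybenzoic acid
Product: 7, Gentiside F, (S)-16-methyloctadecyl 2,3-dihydroxybenzoate
Conditions: 6 (1.5 equiv), PPh3 (1.3 equiv), DIAD (1.3 equiv), THF, 0 °C → rt
Reagents that add atoms: 2,3-dihydroxybenzoic acid, O=C(O)c1cccc(O)c1O (PPh3 and DIAD leave no atoms)
Why: Chemoselective Mitsunobu esterification of an unprotected phenolic acid, where only the CO2H (pKa about 3, against about 10–13 for the phenols) protonates the betaine and the carboxylate displaces the primary alkoxyphosphonium; the reaction is at C1, so the remote C16 stereocentre is untouched.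

## Compound list

1 | 11-bromoundec-1-ene | C=CCCCCCCCCCBr | starting material
2 | 6-bromohexan-1-ol | OCCCCCCBr | starting material
3 | heptadec-16-en-1-ol | OCCCCCCCCCCCCCCCC=C | intermediate
4 | triethylaluminium | CC[Al](CC)CC | starting material (reagent supplying C17–C18)
5 | (S)-16-methyloctadecan-1-ol | CC[C@H](C)CCCCCCCCCCCCCCCO | intermediate
6 | 2,3-dihydroxybenzoic acid | O=C(O)c1cccc(O)c1O | starting material
7 | Gentiside F, (S)-16-methyloctadecyl 2,3-dihydroxybenzoate | CC[C@H](C)CCCCCCCCCCCCCCCOC(=O)c1cccc(O)c1O | target

## Summary

Total steps: 3. Longest linear sequence: 3 (1/2 → 3 → 5 → 7). No protecting groups are used.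

Steps most likely to fail, each with a fallback that changes the approach:

1. **Step 2 (ZACA).** This is the accepted risk of the route.
   - The ee ceiling is about 90–95%, so the product is enantioenriched, not enantiopure, and a remote Me/Et stereocentre on a waxy chain cannot be upgraded by crystallisation or chromatography.
   - β-H hydroalumination gives n-heptadecanol, which is only separable by reverse-phase HPLC; residual alkene is removed on AgNO3–silica.
   - Fallback: a chiral-pool radical coupling that replaces steps 1–2. Mixed Kolbe electrolysis of (S)-3-methylpentanoic acid (5 equiv) with 15-hydroxypentadecanoic acid (KOH 0.1 equiv, MeOH, Pt electrodes, constant current, 45 °C) gives 5 directly. The radical is β to the stereocentre, so enantiopurity is fixed by the starting acid.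

2. **Step 3 (unprotected Mitsunobu).** The 3-OH may be O-alkylated, or the catechol may be tied up as a benzodioxaphosphorane, lowering the yield.
   - Fallback: a protected acyl-donor route. Acylate 5 with 2,3-bis(benzyloxy)benzoyl chloride (Et3N, DMAP, CH2Cl2), then remove both benzyl groups with H2, Pd/C.

3. **Step 1 (Cu-catalysed alkyl–alkyl coupling).** Wurtz homocoupling of the Grignard and poor solubility or reactivity of the bromo-alkoxide are the likely problems.
   - Fallback: make 3 without any sp3–sp3 coupling. Reduce commercial 16-hexadecanolide with DIBAL (−78 °C) to the lactol, then methylenate with Ph3P=CH2 (THF) to give heptadec-16-en-1-ol.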